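Both ketone rings of the 16-membered bis-quinolizidine are made at once. In each half the C2 carbonyl of ring A (N5, C4, C3, C2, C1, C9a) lies between C1, which carries the macrocycle tether, and C3. A double Dieckmann condensation therefore forms C2–C3 in both halves from a macrocyclic bis(piperidine) that carries a methyl ester on each C1 and a tert-butyl propanoate on each N5. The two piperidines are the enantiomers of one cis-hydrogenation product, one of them epimerised at C9a, and two ester-enolate alkylations build the macrocycle. The β-keto esters then direct C3 methylation; acid-mediated ester loss and a final base equilibration set C1 and C3.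

Key step: step 15

Remark (locants): C1–C9a are the quinolizidine locants of each half of the target. "Trans half" = (1S,3S,9R,9aR), built from the (2S,3R)-piperidine; "cis half" = (1R,3S,9S,9aR), built from the (2S,3S)-piperidine (cis/trans refers to H9 versus H9a).
Assumption 1: the enantiomer of the acid in step 4 is chosen so that the less soluble salt contains the (2S,3S)-amine (to be confirmed by X-ray of the salt); the mirror-image acid then serves in step 5.
Assumption 2: the two enolate alkylations are not relied on for the configuration at C1. Compounds 17–26 are drawn as the C1 epimers that map onto the target, C1 epimers formed alongside are carried on, and C1 and C3, both α to the C2 ketone, are brought to the target configuration by the equilibration in step 18.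

Step 1
Reactants: 1 3-bromo-2-methylpyridine; 2 dimethyl carbonate
Product: 3 methyl 2-(3-bromopyridin-2-yl)acetate
Conditions: LiN(iPr)2 (2.1 equiv), THF, −78 °C; then 2, −78 → 0 °C; aq NH4Cl
Reagents that add atoms: none
Why: Lateral lithiation of the 2-methyl group followed by Claisen-type C-acylation with the carbonate is the standard entry to 2-pyridylacetates, the second equivalent of base storing the more acidic product as its enolate and the low temperature sparing the C–Br bond.

Step 2
Reactants: 3 methyl 2-(3-bromopyridin-2-yl)acetate; 4 pent-4-yn-1-ol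
Product: 5 methyl 2-[3-(5-hydroxypent-1-yn-1-yl)pyridin-2-yl]acetate
Conditions: PdCl2(PPh3)2 (3 mol %), CuI (5 mol %), Et3N–THF, 60 °C
Reagents that add atoms: none
Why: Sonogashira coupling of the electron-poor 3-bromopyridine with the terminal alkyne tolerates the free alcohol and the ester and brings in all five tether carbons with their terminal oxygen in one bond formation.

Step 3
Reactants: 5 methyl 2-[3-(5-hydroxypent-1-yn-1-yl)pyridin-2-yl]acetate
Product: 6 rac-cis-methyl 2-[3-(5-hydroxypentyl)piperidin-2-yl]acetate
Conditions: H2 (4 bar), PtO2 (10 mol %), AcOH, rt; then aq K2CO3, CH2Cl2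
Reagents that add atoms: none
Why: Heterogeneous catalytic hydrogenation saturates the alkyne and then the protonated pyridine, the ring hydrogens arriving from the catalyst face so that C2 and C3 should emerge cis (as the racemate).

Step 4
Reactants: 6 rac-cis-methyl 2-[3-(5-hydroxypentyl)piperidin-2-yl]acetate
Product: 7 1:1 salt of methyl 2-[(2S,3S)-3-(5-hydroxypentyl)piperidin-2-yl]acetate with O,O′-di-p-toluoyltartaric acid
Conditions: O,O′-di-p-toluoyltartaric acid (0.5 equiv based on rac-6; enantiomer chosen to crystallise the (2S,3S)-amine), MeOH–acetone, crystallise to constant rotation; mother liquor kept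
Reagents that add atoms: O,O′-di-p-toluoyltartaric acid, C(C(C(=O)O)OC(=O)c1ccc(C)cc1)(C(=O)O)OC(=O)c1ccc(C)cc1
Why: Classical resolution by diastereomeric salt formation with half an equivalent of the diacyl tartaric acid, in which the less soluble salt of one enantiomer of the basic secondary amine should crystallise while the antipode stays in solution as the free base and no bond to a stereocentre is touched.

Step 5
Reactants: 6 rac-cis-methyl 2-[3-(5-hydroxypentyl)piperidin-2-yl]acetate (the portion left in the step 4 mother liquor, enriched in the (2R,3R) antipode)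
Product: 8 1:1 salt of methyl 2-[(2R,3R)-3-(5-hydroxypentyl)piperidin-2-yl]acetate with O,O′-di-p-toluoyltartaric acid
Conditions: step 4 mother liquor evaporated; O,O′-di-p-toluoyltartaric acid (1 equiv based on the amine present; enantiomer chosen to crystallise the (2R,3R)-amine), MeOH–acetone, crystallise to constant rotation
Reagents that add atoms: O,O′-di-p-toluoyltartaric acid, C(C(C(=O)O)OC(=O)c1ccc(C)cc1)(C(=O)O)OC(=O)c1ccc(C)cc1
Why: The same diastereomeric-salt resolution with the mirror-image acid should crystallise the antipodal amine from the enriched mother-liquor material and leave the residual (2S,3S)-amine in solution, so that both enantiomers of 6 are used.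

Step 6
Reactants: 8 1:1 salt of the (2R,3R)-amine with O,O′-di-p-toluoyltartaric acid
Product: 11 methyl 2-[(2S,3R)-3-(5-hydroxypentyl)piperidin-2-yl]acetate (trans), via free (2R,3R)-amine 9 (not isolated), via amino enoate 10 (not isolated)
Conditions: aq K2CO3, CH2Cl2 (free base); then NaOMe (1 equiv), MeOH, 65 °C; remaining cis isomer separated by chromatography and resubmitted
Reagents that add atoms: none
Why: Base-mediated retro-aza-Michael/aza-Michael equilibration (E1cB opening to 10 and 6-exo-trig reclosure) inverts only C2, and the N–H piperidine should settle in the trans-diequatorial 2,3-arrangement while C3 is untouched, so that (2R,3R) becomes (2S,3R).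

Step 7
Reactants: 7 1:1 salt of the (2S,3S)-amine with O,O′-di-p-toluoyltartaric acid
Product: 13 tert-butyl (2S,3S)-3-(5-hydroxypentyl)-2-(2-methoxy-2-oxoethyl)piperidine-1-carboxylate, via free (2S,3S)-amine 12 (not isolated)
Conditions: Boc2O (1.1 equiv), NaHCO3, THF–H2O, rt
Reagents that add atoms: di-tert-butyl dicarbonate, CC(C)(C)OC(=O)OC(=O)OC(C)(C)C
Why: Carbamate formation under Schotten–Baumann conditions frees the amine from its salt and acylates nitrogen much faster than the primary alcohol, giving a base-stable N-protecting group for the enolate steps.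

Step 8
Reactants: 11 methyl 2-[(2S,3R)-3-(5-hydroxypentyl)piperidin-2-yl]acetate
Product: 14 tert-butyl (2S,3R)-3-(5-hydroxypentyl)-2-(2-methoxy-2-oxoethyl)piperidine-1-carboxylate
Conditions: Boc2O (1.1 equiv), CH2Cl2, rt
Reagents that add atoms: di-tert-butyl dicarbonate, CC(C)(C)OC(=O)OC(=O)OC(C)(C)C
Why: Carbamate formation is selective for the secondary amine over the primary alcohol and also removes the N–H that allowed ring opening in step 6, so the trans configuration is locked.

Step 9
Reactants: 13 tert-butyl (2S,3S)-3-(5-hydroxypentyl)-2-(2-methoxy-2-oxoethyl)piperidine-1-carboxylate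
Product: 15 tert-butyl (2S,3S)-3-(5-iodopentyl)-2-(2-methoxy-2-oxoethyl)piperidine-1-carboxylate
Conditions: I2, PPh3, imidazole, CH2Cl2, 0 °C → rt
Reagents that add atoms: iodine, [I][I]
Why: Appel-type iodination converts the primary alcohol through its alkoxyphosphonium ion by SN2 displacement and leaves carbamate, ester and both stereocentres untouched.

Step 10
Reactants: 14 tert-butyl (2S,3R)-3-(5-hydroxypentyl)-2-(2-methoxy-2-oxoethyl)piperidine-1-carboxylate
Product: 16 tert-butyl (2S,3R)-3-(5-chloropentyl)-2-(2-methoxy-2-oxoethyl)piperidine-1-carboxylate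
Conditions: PPh3, N-chlorosuccinimide, CH2Cl2, 0 °C → rt
Reagents that add atoms: N-chlorosuccinimide, O=C1CCC(=O)N1Cl
Why: Appel-type chlorination gives a primary chloride that is inert toward ester enolates at low temperature and therefore serves as a latent iodide without any protecting-group steps.

Step 11
Reactants: 16 tert-butyl (2S,3R)-3-(5-chloropentyl)-2-(2-methoxy-2-oxoethyl)piperidine-1-carboxylate; 15 tert-butyl (2S,3S)-3-(5-iodopentyl)-2-(2-methoxy-2-oxoethyl)piperidine-1-carboxylate
Product: 17 methyl (2S)-2-[(2R,3R)-1-(tert-butoxycarbonyl)-3-(5-chloropentyl)piperidin-2-yl]-7-[(2S,3S)-1-(tert-butoxycarbonyl)-2-(2-methoxy-2-oxoethyl)piperidin-3-yl]heptanoate (trans half alkylated at C1; its piperidine geometry is that of 16, the C2 descriptor changing only through the priority switch)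
Conditions: 16 (1.3 equiv), LiN(iPr)2 (1.35 equiv), THF, −78 °C; then 15 (1.0 equiv), DMPU, −78 → −40 °C; aq NH4Cl
Reagents that add atoms: none
Why: Ester-enolate alkylation, in which the lithium enolate of the N-Boc piperidin-2-ylacetate displaces the primary iodide by SN2 much faster than the chloride of its own chain, as in known alkylations of such enolates with ω-chloroalkyl iodides, the new C1 centre not being relied upon (assumption 2).

Step 12
Reactants: 17 open-chain dimer, chloride
Product: 18 methyl (2S)-2-[(2R,3R)-1-(tert-butoxycarbonyl)-3-(5-iodopentyl)piperidin-2-yl]-7-[(2S,3S)-1-(tert-butoxycarbonyl)-2-(2-methoxy-2-oxoethyl)piperidin-3-yl]heptanoate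
Conditions: NaI (5 equiv), butan-2-one, 80 °C
Reagents that add atoms: sodium iodide, [Na+].[I-]
Why: Finkelstein halide exchange, driven by precipitation of NaCl, unmasks the second electrophile without affecting the esters, the carbamates or any stereocentre.

Step 13
Reactants: 18 open-chain dimer, iodide
Product: 19 macrocyclic bis(N-Boc-piperidine) dimethyl diester (16-membered carbocycle C1–C9a–C9–(CH2)5–C1′–C9a′–C9′–(CH2)5; trans half 1S,9R,9aR; cis half 1R,9S,9aR)
Conditions: LiN(SiMe3)2 (3 equiv), THF–DMPU, −40 °C, 18 added by syringe pump (final 2 mM), then −40 → −20 °C; aq NH4Cl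
Reagents that add atoms: none
Why: Intramolecular ester-enolate alkylation under high dilution, in which the base removes a proton from the unbranched CH2CO2Me group of the cis half rather than the hindered tertiary C1–H of the trans half and the enolate closes the 16-membered ring on the primary iodide, the new C1 centre again being left to step 18.

Step 14
Reactants: 19 macrocyclic bis(N-Boc-piperidine) dimethyl diester; 20 tert-butyl acrylate
Product: 22 macrocyclic tetraester (methyl ester on each C1 and tert-butyl 3-propanoate on each N5), via macrocyclic bis(piperidine) diester 21 (not isolated)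
Conditions: CF3CO2H–CH2Cl2 (1:4), 0 °C → rt; evaporate; then 20 (6 equiv), Et3N (6 equiv), MeOH, 50 °C
Reagents that add atoms: none
Why: Acidolytic Boc cleavage followed by double aza-Michael addition of the liberated secondary amines to the acrylate installs both N5 propanoates without creating or touching a stereocentre.

Step 15
Reactants: 22 macrocyclic tetraester
Product: 23 macrocyclic bis(3-tert-butoxycarbonylquinolizidin-2-one), drawn as the bis-enol (trans half 1S,9R,9aR; cis half 1R,9S,9aR)
Conditions: LiN(SiMe3)2 (5 equiv), THF, −78 → 0 °C; aq NH4Cl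
Reagents that add atoms: none
Why: LiN(SiMe3)2 reversibly deprotonates the α-CH2 of each tert-butyl propanoate (C3), the enolate adds to the methyl ester carbonyl on C1 (the future C2), methoxide is expelled, and the β-keto ester formed is deprotonated at once at C3, which pulls every equilibrium toward the ring-closed enolate in both halves. The closest known reaction type is the Dieckmann cyclisation of N-(2-alkoxycarbonylethyl)piperidin-2-ylacetates to 3-alkoxycarbonylquinolizidin-2-ones. Each ring A (N5, C4, C3, C2, C1, C9a) is closed 6-exo-trig by attack of C3 on the exocyclic ester carbonyl. No stereocentre is created, since C3 is trigonal in the enolate, and C9 and C9a pass through unchanged. The step needs C2–C3 rather than C1–C(propanoate) bond formation, which is secured three ways: the tert-butyl ester is a poor acyl acceptor, the tertiary C1–H is hindered, and only the C3-closed product has an acidic C–H between two carbonyls and so survives as its enolate. It also needs C9a to stay intact, which the non-nucleophilic amide base at or below 0 °C and the poor leaving-group ability of the trialkylamine nitrogen secure, while any partial C1 epimerisation is harmless because C1 is re-equilibrated in step 18.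

Step 16
Reactants: 23 macrocyclic bis(3-tert-butoxycarbonylquinolizidin-2-one)
Product: 24 macrocyclic bis(3-methyl-3-tert-butoxycarbonylquinolizidin-2-one) (quaternary C3 centres of either configuration)
Conditions: KOtBu (2.1 equiv), THF, 0 °C; then MeI (2.1 equiv), 0 °C → rt
Reagents that add atoms: iodomethane, CI
Why: C-Alkylation of β-keto ester enolates, in which the preformed potassium enolates should outcompete the hindered tertiary amines for one equivalent of MeI per ring (as in the C-methylation of N-benzyl-3-alkoxycarbonyl-4-piperidones), the quaternary C3 centres formed being erased in step 17.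

Step 17
Reactants: 24 macrocyclic bis(3-methyl-3-tert-butoxycarbonylquinolizidin-2-one)
Product: 26 macrocyclic bis(3-methylquinolizidin-2-one) as a mixture of C3 epimers, via bis(β-keto acid) 25 (not isolated)
Conditions: CF3CO2H–CH2Cl2 (1:2), rt; evaporate; toluene, 80 °C; aq NaHCO3
Reagents that add atoms: none
Why: Acidolysis of the tert-butyl esters and thermal decarboxylation of the β-keto acids through their enols proceed with both nitrogens protonated, so that retro-Mannich and retro-aza-Michael cleavage are shut off and C9 and C9a survive, while C3 is reprotonated unselectively.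

Step 18
Reactants: 26 macrocyclic bis(3-methylquinolizidin-2-one), C3-epimer mixture
Product: 27 target CNP0268544.8, (1S,3S,9R,9aR)/(1′R,3′S,9′S,9a′R) macrocyclic bis(3-methylquinolizidin-2-one)
Conditions: K2CO3, MeOH, rt, followed to constant composition; crystallisation
Reagents that add atoms: none
Why: Base-mediated epimerisation through the C2 enolates (thermodynamic control) should deliver the target because, with C9 and C9a fixed, each trans-fused chair–chair quinolizidinone is most stable with the C3 methyl equatorial and with the C1 and C9 tethers one axial and one equatorial (avoiding the 1,9 syn-pentane contact), which is the target arrangement in both halves, and mild carbonate at room temperature should not open the β-amino ketone at C9a.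

Compound list
1 | 3-bromo-2-methylpyridine | Cc1ncccc1Br | starting material
2 | dimethyl carbonate | COC(=O)OC | starting material
3 | methyl 2-(3-bromopyridin-2-yl)acetate | COC(=O)Cc1ncccc1Br | intermediate
4 | pent-4-yn-1-ol | C#CCCCO | starting material
5 | methyl 2-[3-(5-hydroxypent-1-yn-1-yl)pyridin-2-yl]acetate | COC(=O)Cc1ncccc1C#CCCCO | intermediate
6 | rac-cis-methyl 2-[3-(5-hydroxypentyl)piperidin-2-yl]acetate (1:1 (2S,3S) and (2R,3R)) | COC(=O)C[C@@H]1NCCC[C@@H]1CCCCCO.COC(=O)C[C@H]1NCCC[C@H]1CCCCCO | intermediate
7 | 1:1 salt of methyl 2-[(2S,3S)-3-(5-hydroxypentyl)piperidin-2-yl]acetate with O,O′-di-p-toluoyltartaric acid (one enantiomer; the structures do not show the hand of the acid, free or in salts 7 and 8) | COC(=O)C[C@@H]1[NH2+]CCC[C@@H]1CCCCCO.C(C(C(=O)O)OC(=O)c1ccc(C)cc1)(C(=O)[O-])OC(=O)c1ccc(C)cc1 | intermediate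
8 | 1:1 salt of methyl 2-[(2R,3R)-3-(5-hydroxypentyl)piperidin-2-yl]acetate with O,O′-di-p-toluoyltartaric acid | COC(=O)C[C@H]1[NH2+]CCC[C@H]1CCCCCO.C(C(C(=O)O)OC(=O)c1ccc(C)cc1)(C(=O)[O-])OC(=O)c1ccc(C)cc1 | intermediate
9 | methyl 2-[(2R,3R)-3-(5-hydroxypentyl)piperidin-2-yl]acetate (cis, free base) | COC(=O)C[C@H]1NCCC[C@H]1CCCCCO | intermediate (not isolated)
10 | methyl (2E,4R)-7-amino-4-(5-hydroxypentyl)hept-2-enoate | COC(=O)/C=C/[C@H](CCCCCO)CCCN | intermediate (not isolated)
11 | methyl 2-[(2S,3R)-3-(5-hydroxypentyl)piperidin-2-yl]acetate (trans) | COC(=O)C[C@@H]1NCCC[C@H]1CCCCCO | intermediate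
12 | methyl 2-[(2S,3S)-3-(5-hydroxypentyl)piperidin-2-yl]acetate (cis, free base) | COC(=O)C[C@@H]1NCCC[C@@H]1CCCCCO | intermediate (not isolated)
13 | tert-butyl (2S,3S)-3-(5-hydroxypentyl)-2-(2-methoxy-2-oxoethyl)piperidine-1-carboxylate | COC(=O)C[C@@H]1N(C(=O)OC(C)(C)C)CCC[C@@H]1CCCCCO | intermediate
14 | tert-butyl (2S,3R)-3-(5-hydroxypentyl)-2-(2-methoxy-2-oxoethyl)piperidine-1-carboxylate | COC(=O)C[C@@H]1N(C(=O)OC(C)(C)C)CCC[C@H]1CCCCCO | intermediate
15 | tert-butyl (2S,3S)-3-(5-iodopentyl)-2-(2-methoxy-2-oxoethyl)piperidine-1-carboxylate | COC(=O)C[C@@H]1N(C(=O)OC(C)(C)C)CCC[C@@H]1CCCCCI | intermediate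
16 | tert-butyl (2S,3R)-3-(5-chloropentyl)-2-(2-methoxy-2-oxoethyl)piperidine-1-carboxylate | COC(=O)C[C@@H]1N(C(=O)OC(C)(C)C)CCC[C@H]1CCCCCCl | intermediate
17 | methyl (2S)-2-[(2R,3R)-1-(tert-butoxycarbonyl)-3-(5-chloropentyl)piperidin-2-yl]-7-[(2S,3S)-1-(tert-butoxycarbonyl)-2-(2-methoxy-2-oxoethyl)piperidin-3-yl]heptanoate | ClCCCCC[C@@H]1CCCN(C(=O)OC(C)(C)C)[C@H]1[C@@H](C(=O)OC)CCCCC[C@H]2CCCN(C(=O)OC(C)(C)C)[C@H]2CC(=O)OC | intermediate
18 | methyl (2S)-2-[(2R,3R)-1-(tert-butoxycarbonyl)-3-(5-iodopentyl)piperidin-2-yl]-7-[(2S,3S)-1-(tert-butoxycarbonyl)-2-(2-methoxy-2-oxoethyl)piperidin-3-yl]heptanoate | ICCCCC[C@@H]1CCCN(C(=O)OC(C)(C)C)[C@H]1[C@@H](C(=O)OC)CCCCC[C@H]2CCCN(C(=O)OC(C)(C)C)[C@H]2CC(=O)OC | intermediate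
19 | macrocyclic bis(N-Boc-piperidine) dimethyl diester (trans half 1S,9R,9aR; cis half 1R,9S,9aR) | N1(C(=O)OC(C)(C)C)CCC[C@H]2CCCCC[C@@H](C(=O)OC)[C@@H]3N(C(=O)OC(C)(C)C)CCC[C@@H]3CCCCC[C@H](C(=O)OC)[C@H]12 | intermediate
20 | tert-butyl acrylate | C=CC(=O)OC(C)(C)C | starting material
21 | macrocyclic bis(piperidine) dimethyl diester (present as its bis-trifluoroacetate) | N1CCC[C@H]2CCCCC[C@@H](C(=O)OC)[C@@H]3NCCC[C@@H]3CCCCC[C@H](C(=O)OC)[C@H]12 | intermediate (not isolated)
22 | macrocyclic tetraester: C1 methyl esters, N5 tert-butyl 3-propanoates (key-step precursor) | N1(CCC(=O)OC(C)(C)C)CCC[C@H]2CCCCC[C@@H](C(=O)OC)[C@@H]3N(CCC(=O)OC(C)(C)C)CCC[C@@H]3CCCCC[C@H](C(=O)OC)[C@H]12 | intermediate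
23 | macrocyclic bis(3-tert-butoxycarbonylquinolizidin-2-one), bis-enol (key-step product) | CC(C)(C)OC(=O)C=1CN2CCC[C@H]3CCCCC[C@H]4C(O)=C(C(=O)OC(C)(C)C)CN5CCC[C@H](CCCCC[C@H](C=1O)[C@@H]32)[C@H]45 | intermediate
24 | macrocyclic bis(3-methyl-3-tert-butoxycarbonylquinolizidin-2-one), C3 unassigned | CC(C)(C)OC(=O)C1(C)CN2CCC[C@H]3CCCCC[C@H]4C(=O)C(C)(C(=O)OC(C)(C)C)CN5CCC[C@H](CCCCC[C@H](C1=O)[C@@H]32)[C@H]45 | intermediate
25 | macrocyclic bis(3-carboxy-3-methylquinolizidin-2-one) (present as its bis-ammonium trifluoroacetate) | OC(=O)C1(C)CN2CCC[C@H]3CCCCC[C@H]4C(=O)C(C)(C(O)=O)CN5CCC[C@H](CCCCC[C@H](C1=O)[C@@H]32)[C@H]45 | intermediate (not isolated)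
26 | macrocyclic bis(3-methylquinolizidin-2-one), C3-epimer mixture | CC1CN2CCC[C@H]3CCCCC[C@H]4C(=O)C(C)CN5CCC[C@H](CCCCC[C@H](C1=O)[C@@H]32)[C@H]45 | intermediate
27 | CNP0268544.8, (1S,3S,9R,9aR)/(1′R,3′S,9′S,9a′R) macrocyclic bis(3-methylquinolizidin-2-one) | C[C@H]1CN2CCC[C@H]3CCCCC[C@H]4C(=O)[C@@H](C)CN5CCC[C@H](CCCCC[C@H](C1=O)[C@@H]32)[C@H]45 | target

Total step count: 18
Longest linear sequence: 15 steps (1, 2, 3, 5, 6, 8, 10, 11, 12, 13, 14, 15, 16, 17, 18)

Steps most likely to fail

Step 13 (macrocyclisation). The dilute lithium enolate may be consumed by intermolecular alkylation to oligomers, or may expel the carbamate nitrogen (E1cB ring opening, which would also erode C9a) before it reaches the iodide. The fallback sets out from 17 and exchanges the hard ester enolate for a soft malonate anion. The CH2CO2Me group is deprotonated with LiN(SiMe3)2 (2.2 equiv, THF, −78 °C) and C-acylated with allyl chloroformate to give the allyl methyl malonate chloride F1. NaI in butan-2-one gives the allyl methyl malonate iodide F2. Cs2CO3 in MeCN at high dilution closes the ring to the macrocyclic allyl methyl malonate F3. Pd(PPh3)4 with morpholine removes the allyl group to give the macrocyclic malonic half-acid F4, which loses CO2 in toluene at 100 °C. The route is rejoined at 19.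

Step 6 (C2 epimerisation). Alkoxide-mediated ring opening of the N–H β-amino ester may be too slow, or the equilibrium may stop short of a useful trans preference. The fallback sets out from 8 and makes opening irreversible and reclosure kinetic. Boc2O under Schotten–Baumann conditions gives the N-Boc-(2R,3R)-piperidine F5. LiN(SiMe3)2 (3 equiv, THF, −78 → 0 °C, acetic acid quench) expels the carbamate nitrogen from the ester enolate to give the open-chain Boc-amino enoate F6. HCl in MeOH removes the Boc group, and neutralisation (Et3N, MeOH, 0 °C → rt) releases amino enoate 10. This closes by 6-exo-trig aza-Michael addition through the chair with both substituents equatorial. The route is rejoined at 11.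

Step 15 (double Dieckmann). The second ring may close slowly on the hindered C1 ester, so that the long-lived propanoate enolate loses acrylate (retro-aza-Michael) or C1 enolisation opens C9a. The fallback sets out from 19 and closes ring A by an intramolecular Mannich reaction at C3–C4 instead. MeNHOMe·HCl with iPrMgCl (THF, −20 °C) converts both esters to the macrocyclic bis(N-methoxy-N-methylamide) F7. EtMgBr gives the macrocyclic bis(ethyl ketone) F8. CF3CO2H removes the Boc groups to give the macrocyclic bis(amino ethyl ketone) F9 as its salt. Aqueous formaldehyde (EtOH, AcOH/NaOAc, 50 °C) forms each N5 methyleneiminium ion, which is attacked by the enol of the ethyl ketone at C3 (6-endo-trig) with the C3 methyl already in place. The route is rejoined at 26, and step 18 follows.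

Further compounds
F1 | step 13 | open-chain dimer, chloride, with CH(CO2Me)(CO2allyl) on the cis-half piperidine | ClCCCCC[C@@H]1CCCN(C(=O)OC(C)(C)C)[C@H]1[C@@H](C(=O)OC)CCCCC[C@H]2CCCN(C(=O)OC(C)(C)C)[C@H]2C(C(=O)OC)C(=O)OCC=C
F2 | step 13 | open-chain dimer, iodide, with CH(CO2Me)(CO2allyl) on the cis-half piperidine | ICCCCC[C@@H]1CCCN(C(=O)OC(C)(C)C)[C@H]1[C@@H](C(=O)OC)CCCCC[C@H]2CCCN(C(=O)OC(C)(C)C)[C@H]2C(C(=O)OC)C(=O)OCC=C
F3 | step 13 | macrocyclic bis(N-Boc-piperidine) with allyl methyl malonate at C1 of the cis half | N1(C(=O)OC(C)(C)C)CCC[C@H]2CCCCCC(C(=O)OC)(C(=O)OCC=C)[C@@H]3N(C(=O)OC(C)(C)C)CCC[C@@H]3CCCCC[C@H](C(=O)OC)[C@H]12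
F4 | step 13 | macrocyclic bis(N-Boc-piperidine) with malonic half-acid methyl ester at C1 of the cis half | N1(C(=O)OC(C)(C)C)CCC[C@H]2CCCCCC(C(=O)OC)(C(O)=O)[C@@H]3N(C(=O)OC(C)(C)C)CCC[C@@H]3CCCCC[C@H](C(=O)OC)[C@H]12
F5 | step 6 | tert-butyl (2R,3R)-3-(5-hydroxypentyl)-2-(2-methoxy-2-oxoethyl)piperidine-1-carboxylate | COC(=O)C[C@H]1N(C(=O)OC(C)(C)C)CCC[C@H]1CCCCCO
F6 | step 6 | methyl (2E,4R)-7-[(tert-butoxycarbonyl)amino]-4-(5-hydroxypentyl)hept-2-enoate | COC(=O)/C=C/[C@H](CCCCCO)CCCNC(=O)OC(C)(C)C
F7 | step 15 | macrocyclic bis(N-Boc-piperidine) bis(N-methoxy-N-methylamide) | N1(C(=O)OC(C)(C)C)CCC[C@H]2CCCCC[C@@H](C(=O)N(C)OC)[C@@H]3N(C(=O)OC(C)(C)C)CCC[C@@H]3CCCCC[C@H](C(=O)N(C)OC)[C@H]12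
F8 | step 15 | macrocyclic bis(N-Boc-piperidine) bis(ethyl ketone) | N1(C(=O)OC(C)(C)C)CCC[C@H]2CCCCC[C@@H](C(=O)CC)[C@@H]3N(C(=O)OC(C)(C)C)CCC[C@@H]3CCCCC[C@H](C(=O)CC)[C@H]12
F9 | step 15 | macrocyclic bis(piperidine) bis(ethyl ketone) | N1CCC[C@H]2CCCCC[C@@H](C(=O)CC)[C@@H]3NCCC[C@@H]3CCCCC[C@H](C(=O)CC)[C@H]12
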